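The data are simulated for an exercise, and the scatter is random.

The pitfall in a row of rising charges is to read the solid reagent as a ceiling on the target. The suspect list lets its dissolved form, the partner, leave by two steps: with the tight pair to the target, and with the loose pair to the isomer of the product.

| setting | north | dusk | midnight | noon | summer |
|---|---|---|---|---|---|
| starting material | 0.14 M (in portions, 3) | 0.10 M (in portions, 3) | 0.30 M (in portions, 3) | 1.0 M (in portions, 3) | 2.5 M (in portions, 3) |
| capture agent | 0.010 M | 0.0100 M | 0.0100 M | 0.0100 M | 0.0100 M |
| solid reagent | 0.20 M | 0.200 M | 0.200 M | 0.200 M | 0.200 M |
| remark | run made earlier; portions every 4.0 h | the portions of starting material follow each other after 4.0 h, the first at the start | the portions of starting material follow each other after 4.0 h, the first at the start | the portions of starting material follow each other after 4.0 h, the first at the start | the portions of starting material follow each other after 4.0 h, the first at the start |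
| time |  | 40 h | 40 h | 40 h | 40 h |

- north (time / h: target / %, starting material / %): 1.50: 0.7, 35.3; 3.00: 0.3, 31.0; 6.00: 9.5, 57.7; 10.0: 17.9, 80.2; 20.0: 45.8, 53.5

(readings scatter by 1 percentage point)

- solid reagent is a solid; its amount is given per volume of the solution
- on the list of suspects stand: starting material <-> tight pair; tight pair <-> loose pair; partner + tight pair -> target; partner + loose pair -> isomer of the product; target -> over-reaction product; capture agent + tight pair -> trapped intermediate; solid reagent <-> partner
- at the start none of the solid reagent is in solution
- "hardly changes" means that all values lie within two and a half points (for a concentration: within two and a half percent of the largest)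

- [target] at the end for dusk, midnight, noon, summer, in this order
- the shape of the row from first to last (hardly changes / rises, then falls / falls all the way / rises all the way / falls, then rises)

I count turnovers. Each target or isomer formed consumes one partner, so I compare the charges flask by flask, writing c for a charge:

N(summer) = c(solid reagent) / c(starting material) = 0.0800

This N is my turnover count: the moles of solid reagent charged per mole of starting material charged. The other flasks give:

N(north) = 1.43
N(midnight) = 0.667
N(noon) = 0.200

Midnight looks nearly like north: the same solid reagent and portion interval, with about twice the starting material. Yet north holds more solid reagent than starting material, so its starting material can all be converted. Midnight holds less, which makes the solid reagent its limiting reagent: target and isomer together are bounded by 0.200 M against a charge of 0.30 M.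

North's reading at 20.0 h leaves a gap of 0.7 percentage points in target plus starting material, against a scatter of 1 point. That gap lies within the scatter, so this reading neither shows nor excludes isomer, and it cannot show how the partner divides at 2.5 M. So my own reckoning bounds the sum of target and isomer by 0.200 M and gives no single target value.

The forecast gives 0.08 M, 0.165 M, 0.185 M and 0.19 M, a row that “rises, steeply at first and then barely, though a slight fall at the top is possible”. Its shape is rises all the way.

The flasks give 0.0762 M, 0.181 M, 0.137 M and 0.0972 M, so the row rises, then falls.

    starting material ⇌ tight pair (K = 0.00330, k = 1.90 × 10⁻⁵ s⁻¹)
    tight pair ⇌ loose pair (K = 0.584, k = 4.43 × 10⁻⁴ s⁻¹)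
    partner + tight pair → target (k = 0.462 L mol⁻¹ s⁻¹)
    partner + loose pair → isomer of the product (k = 1.74 L mol⁻¹ s⁻¹)
    target → over-reaction product (k = 2.75 × 10⁻⁸ s⁻¹)
    capture agent + tight pair → trapped intermediate (k = 1.93 × 10⁻⁴ L mol⁻¹ s⁻¹)
    solid reagent ⇌ partner, rate k7*(cs7 - [partner]) while solid is left; crystals form when [partner] > cs7 (solubility = 32.0 mM, k = 7.49 × 10⁻⁵ s⁻¹)

Summer ends with target and isomer together at 7.99 % of the starting material charged, against N = 8.00 %. Noon ends at 20.0 %, against N = 20.0 %. In dusk at 13.9 h, the target step uses partner 22 times as fast as the isomer step. In summer, the target ends at 0.949 times the isomer.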